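**Proposal: a once-rearranged bis-oxolane – two-directional assembly on a desymmetrised divanillin core, then ring transposition of the arm whose phenol is not switched off**

Remark on the chemistry: the oxolane half is taken exactly as written in the target, (2R,3R,4S), with the 2-aryl, 3-hydroxymethyl and 4-arylmethyl groups on one face of the ring (2,3-cis). No other assumption is needed.

## Analysis of the target

The target 21 is an unsymmetrical dimer of two lignan units joined through the aryl–aryl bond of a 2,2'-dihydroxy-3,3'-dimethoxybiphenyl: one half is a 2-aryl-oxolane (O1, C2 aryl, C3 CH2OH, C4 OH and 4-hydroxy-3-methoxybenzyl, C5 H2), the other a 1-aryl-tetralin (C1 aryl, C2 CH2OH, C3 OH and CH2OH, C4 H2, fused guaiacyl ring C4a–C8a). There are six stereocentres: the oxolane is 2R,3R,4S, with all three carbon substituents cis and the tertiary hydroxyl on the other face, and the tetralin is 1S,2S,3S, with aryl and C2 hydroxymethyl trans and the two hydroxymethyl groups trans. Oxolane C3/C4 and tetralin C2/C3 are the same pair of carbons in the same absolute sense; only the benzylic carbon differs, bonded to O1 in one half and to C8a in the other. The biaryl bond has only two ortho substituents, so it is not a stereogenic axis. The sensitive groups are four phenols and the para-oxygenated benzylic C2–O1 bond, which ionises in acid and can be hydrogenolysed; because the 2,3-cis oxolane is the less stable C2 epimer, any acid that reaches it while its aryl ring is electron-rich will epimerise it. The difficulty is therefore threefold: two nearly identical halves on a symmetric biaryl must be told apart, one must be rearranged under the very conditions that would epimerise the other, and the tertiary carbinol next to a tertiary CH is needed twice in the same absolute sense. The strategy rests on one feature: breaking C2–O1 of an oxolane and joining C2 to the ring carbon para to the methoxy group of the benzyl substituent on C4 gives the tetralin, with C3/C4 becoming C2/C3 and the O1–C5H2 unit becoming the hydroxymethyl group on C3. The target is thus a bis-oxolane in which one arm has rearranged.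

## Retrosynthetic reasoning

**21 to 20 to 19 (O–benzyl and O–sulfonyl bonds).** The four phenols are traced back to three benzyl ethers and one tosylate on a biaryl oxygen. The tosylate is not only a protecting group: it is the control element of the key step. It is removed first, reductively and at room temperature, while the molecule is still lipophilic. The benzyl ethers go last by hydrogenolysis, so the final step yields only toluene beside the target.

**19 to 18 (tetralin C1–C8a cut, C2–O1 re-formed).** This is the strategic disconnection. The forward reaction must ionise one benzylic C–O bond and close the six-membered ring with the pendant aryl group, 1,2-trans. Running a substrate with two equivalent arms to half conversion is ruled out. An arm that has not yet closed is in equilibrium with its open cation and would return as the 2,3-trans epimer, so both the recovered material and the surviving half of the product would lose the C2 configuration. The arm that must survive therefore carries a para-sulfonyloxy group in 18 and cannot ionise. The other arm carries a para-benzyloxy group and can.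

**18 to 17 (two C2–H bonds).** The cis relation between aryl and hydroxymethyl is the kinetic outcome of hydride delivery to a 2-aryl oxocarbenium ion from the face opposite the C3 substituent. Both oxolanes are therefore traced to the cyclic hemiketals of 17. The oxolane of 18 that sits on the tosyloxy ring cannot re-ionise, so its C2 centre is fixed from that step on.

**17 to 16 to 14 (oxidation level).** The hemiketals come from benzylic ketones trapped by the C5 hydroxyl, the ketones from benzylic carbinols in 16, and the two primary alcohols of each arm from a lactone in 14. The detour through the carbinol is accepted because it allows the next disconnection.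

**14 to 13 and 4 (two C–C bonds, lactone α-carbon to benzylic carbon).** The cut is made between C3 and the future C2, not between C2 and the aryl ring, for two reasons.
- An aryl-metal route would have to put the hydroxymethyl group on the lactone α-carbon cis to the arylmethyl group. In the aldol mode the incoming carbon becomes the ring carbon C2 and the lactone carbonyl becomes the hydroxymethyl group, so attack anti to the arylmethyl group gives the required C3 configuration.
- The two aldehyde groups of 4 coexist with its aryl tosylate, which an aryl-lithium centre on the same ring would not.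

Both arms are made in one operation from 13 and dialdehyde 4.

**4 to 3 to 2 to 1 (S–O, O–CH2 and aryl–aryl bonds).** The biaryl is the oxidative dimer 2 of two molecules of vanillin 1. Its two phenols are differentiated once, at the start, as benzyl ether and tosylate (3, then 4).

**13 to 12 to 10 to 9 to 8 and 6; 8 to 7; 6 to 5.** The quaternary carbinol is the carbinol carbon of (S)-malic acid 7. Its hydrogen is replaced by the arylmethyl group of bromide 6 (from alcohol 5) with retention, through the tert-butyl dioxolanone 8. Selective reduction of the carboxyl next to the hydroxyl and lactonisation (10, 11, 12) give the lactone. Silylation gives 13.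

## Alternatives that were turned down

Alternative 1: The tetralin is cut at C1–C2.
- Forward key step: acid ionises the diarylmethanol A2 (either carbinol epimer, since that centre is destroyed), and the enamine formed from its tethered aldehyde captures the diarylmethyl cation to give the tetralin aldehyde A1.
- For it: the step is stereoconvergent. The aldehyde sits where the C2 hydroxymethyl group is needed, and C2 can equilibrate through the enamine toward the 1,2-trans product. Because the oxolane would be built afterwards on the aryl bromide of A1, the two halves never have to be told apart and the acid-labile cis-oxolane is never exposed to acid. On this point it is stronger than the chosen plan.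
- Against it: C1 and C2 are both set relative to the remote spiro carbon C3, which must be made enantiopure on its own. Enamine and strong acid must coexist, and the acetonide must survive that acid. Aldehyde reduction, acetonide cleavage and the whole oxolane construction still follow.
- Comparison: linear, with the same kind of quaternary carbinol made twice by different chemistry. The chosen route takes tetralin C2 and C3 unchanged from the oxolane and makes both halves in one two-directional sequence.

Alternative 2: The tetralin is cut at C3–C4.
- Forward key step: hydroxide adds to one carbonyl of the seven-membered dione A4, and a 1,2-shift contracts the ring to the hydroxy acid A3.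
- For it: the tertiary carbinol and its one-carbon substituent arise in one step from two carbonyl groups. Which carbonyl is attacked does not matter for the constitution, since both modes give the same ring-contracted skeleton.
- Against it: the C3 configuration is decided by the face of migration in a flexible seven-membered ring, with only the C2 substituent to bias it. C2 is α to a carbonyl and would epimerise in hydroxide. The benzocycloheptenedione needs a long synthesis of its own, and the acid must still be reduced.
- Comparison: more steps and two open stereochemical questions, against none at C2/C3 in the chosen route. It shares with alternative 1 the advantage that no arm differentiation is needed, but it leaves the oxolane half to a second campaign.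

Alternative 3: The tetralin is cut at C4–C4a.
- Forward key step: acid activates the 3-hydroxyoxetane of A6 and the 3-benzyloxy-4-methoxyphenyl ring attacks one of the two diastereotopic CH2 groups, para to its benzyloxy group, to give the tetralin ester A5. The other CH2 is released as the hydroxymethyl group.
- For it: the C3 carbinol is created by a choice between two CH2 arms without any carbonyl addition. C1 and C2 are set earlier in an open chain, and the site of attack on the arene is unambiguous.
- Against it: Friedel–Crafts alkylation at a primary, neopentyl-type oxetane carbon needs forcing acid. The tertiary oxetanol can ionise or ring-expand under it. The wrong CH2 gives the C3 epimer, with only the C2 centre to prevent that. The ester must still be reduced and the oxolane half built afterwards.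
- Comparison: like the other two, it is as strong as the chosen plan in avoiding the symmetry problem. The chosen plan answers that problem with one sulfonate and gains a mild, well-known isomerisation in place of a forcing cyclisation.

Key step: step 14

## Route

Step 1
Reactants: 1 vanillin (2.0 equiv)
Product: 2 dehydrodivanillin (6,6'-dihydroxy-5,5'-dimethoxybiphenyl-3,3'-dicarbaldehyde)
Conditions: FeSO4·7H2O (cat.), Na2S2O8 (0.5 equiv per 1), H2O, 50 °C
Reagents that add atoms: none
Why: Oxidative phenol coupling that joins two molecules of 1 through C5; the para position is blocked by the formyl group, so the phenoxy radicals should join ortho–ortho and the dimer should precipitate from water.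

Step 2
Reactants: 2 dehydrodivanillin
Product: 3 mono-O-benzyl dehydrodivanillin (6-benzyloxy-6'-hydroxy-5,5'-dimethoxybiphenyl-3,3'-dicarbaldehyde)
Conditions: BnBr (1.0 equiv), K2CO3 (0.55 equiv), DMF, rt; unreacted 2 recycled
Reagents that add atoms: benzyl bromide, BrCc1ccccc1
Why: Williamson etherification under base-limited conditions; the first phenol of a 2,2'-biphenol is the more acidic one (hydrogen-bonded monoanion), so the monoether should dominate and is separable from diol and diether.

Step 3
Reactants: 3 mono-O-benzyl dehydrodivanillin
Product: 4 O-benzyl-O'-tosyl dehydrodivanillin (2'-benzyloxy-5,5'-diformyl-3,3'-dimethoxybiphenyl-2-yl 4-methylbenzenesulfonate)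
Conditions: TsCl, Et3N, DMAP (cat.), CH2Cl2, 0 °C to rt
Reagents that add atoms: p-toluenesulfonyl chloride, Cc1ccc(cc1)S(Cl)(=O)=O
Why: Sulfonylation of the remaining phenol; this one group later decides which arm may ionise and protects the C2 centre of the other arm from acid.

Step 4
Reactants: 5 [4-(benzyloxy)-3-methoxyphenyl]methanol
Product: 6 4-(benzyloxy)-3-methoxybenzyl bromide
Conditions: PBr3, Et2O, 0 °C; used at once
Reagents that add atoms: phosphorus tribromide, BrP(Br)Br
Why: Standard conversion of an electron-rich benzylic alcohol into the bromide through the phosphite ester.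

Step 5
Reactants: 7 (S)-malic acid
Product: 8 cis-dioxolanone acid (2-[(2S,4S)-2-tert-butyl-5-oxo-1,3-dioxolan-4-yl]acetic acid)
Conditions: t-BuCHO, TsOH·H2O (cat.), H2SO4 (cat.), pentane, reflux with water separator; crystallisation of the cis isomer
Reagents that add atoms: pivalaldehyde, CC(C)(C)C=O
Why: Acetalisation of the α-hydroxy acid unit; the cis acetal is favoured and stores the configuration of the carbinol carbon in the acetal carbon (self-regeneration of a stereocentre).

Step 6
Reactants: 8 cis-dioxolanone acid; 6 4-(benzyloxy)-3-methoxybenzyl bromide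
Product: 9 benzylated dioxolanone acid (2-[(2S,4S)-4-(4-benzyloxy-3-methoxybenzyl)-2-tert-butyl-5-oxo-1,3-dioxolan-4-yl]acetic acid)
Conditions: LiN(SiMe3)2 (2.1 equiv), THF, −78 °C; then 6, −78 to −20 °C; aq. HCl work-up
Reagents that add atoms: none
Why: Alkylation of the carboxylate–enolate dianion; the bromide enters the planar ring enolate anti to the tert-butyl group, on the face the hydrogen had occupied, so the quaternary carbinol carbon is formed with retention.

Step 7
Reactants: 9 benzylated dioxolanone acid
Product: 10 dimethyl (2S)-2-(4-benzyloxy-3-methoxybenzyl)-2-hydroxybutanedioate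
Conditions: HCl (1.25 M in MeOH), 50 °C
Reagents that add atoms: methanol, CO
Why: Acid-catalysed methanolysis of the acylal ring together with Fischer esterification of the side-chain acid; the quaternary centre is not touched.

Step 8
Reactants: 10 dimethyl (2S)-2-(4-benzyloxy-3-methoxybenzyl)-2-hydroxybutanedioate
Product: 12 (4S)-4-(4-benzyloxy-3-methoxybenzyl)-4-hydroxyoxolan-2-one, via diol ester 11 (not isolated)
Conditions: BH3·SMe2, NaBH4 (5 mol %), THF, rt; MeOH quench; then TsOH·H2O (cat.), CH2Cl2, rt
Reagents that add atoms: none
Why: Hydroxyl-directed borane reduction: the alkoxyborane at the tertiary hydroxyl delivers hydride only to the neighbouring ester through a five-membered chelate. The resulting 1,2-diol ester then lactonises through its primary hydroxyl onto the remaining ester.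

Step 9
Reactants: 12 (4S)-4-(4-benzyloxy-3-methoxybenzyl)-4-hydroxyoxolan-2-one
Product: 13 (4S)-4-(4-benzyloxy-3-methoxybenzyl)-4-(trimethylsilyloxy)oxolan-2-one
Conditions: 1-(trimethylsilyl)imidazole, CH2Cl2, rt
Reagents that add atoms: 1-(trimethylsilyl)imidazole, C[Si](C)(C)n1ccnc1
Why: Neutral silylation of the tertiary alcohol; the small silyl ether blocks alkoxide chemistry (retro-aldol) in the next step and keeps the oxygen face of the enolate the less hindered one.

Step 10
Reactants: 13 (4S)-4-(4-benzyloxy-3-methoxybenzyl)-4-(trimethylsilyloxy)oxolan-2-one (2.4 equiv); 4 O-benzyl-O'-tosyl dehydrodivanillin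
Product: 14 bis-aldol adduct (2'-benzyloxy-3,3'-dimethoxy-5,5'-bis{hydroxy[(3R,4S)-4-(4-benzyloxy-3-methoxybenzyl)-2-oxo-4-(trimethylsilyloxy)oxolan-3-yl]methyl}biphenyl-2-yl 4-methylbenzenesulfonate; carbinol centres as a mixture)
Conditions: LiN(SiMe3)2 (2.5 equiv), THF, −78 °C; then 4 in THF, −78 °C; AcOH quench at −78 °C
Reagents that add atoms: none
Why: Two-directional aldol addition of the lactone lithium enolate. Each aldehyde should add to the enolate face opposite the arylmethyl group (the silyloxy group is the smaller neighbour), as in aldol reactions of 3-benzylbutanolides, which sets C3 (3R) in both arms. The carbinol centres need no control because step 12 removes them, and at −78 °C neither silanolate elimination nor attack on the tosylate should compete.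

Step 11
Reactants: 14 bis-aldol adduct
Product: 16 octaol (2'-benzyloxy-3,3'-dimethoxy-5,5'-bis[(2R,3S)-3-(4-benzyloxy-3-methoxybenzyl)-1,3,4-trihydroxy-2-(hydroxymethyl)butyl]biphenyl-2-yl 4-methylbenzenesulfonate; C1 carbinols as a mixture), via bis-silyl hexaol 15 (not isolated)
Conditions: LiBH4, THF, 0 °C to rt; MeOH quench; then Bu4NF, AcOH, THF, 0 °C
Reagents that add atoms: none
Why: Lithium borohydride reduces both lactones to diols and leaves the aryl tosylate and benzyl ethers alone; buffered fluoride then removes the tertiary trimethylsilyl ethers, whose task ended with the aldol step.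

Step 12
Reactants: 16 octaol
Product: 17 bis-lactol (2'-benzyloxy-3,3'-dimethoxy-5,5'-bis[(3S,4S)-4-(4-benzyloxy-3-methoxybenzyl)-2,4-dihydroxy-3-(hydroxymethyl)oxolan-2-yl]biphenyl-2-yl 4-methylbenzenesulfonate; anomers)
Conditions: activated MnO2 (excess), CH2Cl2, rt
Reagents that add atoms: none
Why: Manganese dioxide oxidises only the two benzylic secondary alcohols; each aryl ketone should be captured at once by its C5 hydroxyl as the five-membered hemiketal, which masks the β-hydroxy ketone against retro-aldol cleavage and C3 epimerisation.

Step 13
Reactants: 17 bis-lactol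
Product: 18 bis-oxolane (2'-benzyloxy-3,3'-dimethoxy-5,5'-bis[(2R,3R,4S)-4-(4-benzyloxy-3-methoxybenzyl)-4-hydroxy-3-(hydroxymethyl)oxolan-2-yl]biphenyl-2-yl 4-methylbenzenesulfonate)
Conditions: Et3SiH, BF3·OEt2, CH2Cl2, −78 to −40 °C; Et3N then aq. NaHCO3 at −40 °C
Reagents that add atoms: none
Why: Ionic reduction of the cyclic hemiketals through 2-aryl oxocarbenium ions. Hydride should enter from the face opposite the C3 hydroxymethyl and C4 arylmethyl groups (the face of the small C4 hydroxyl), giving the 2,3-cis (2R) oxolanes, the known kinetic outcome for 3-substituted 2-aryl lactols at low temperature. The oxolane on the tosyloxy ring cannot re-ionise, so its C2 is fixed; later epimerisation of the other arm would be harmless because that centre is destroyed in step 14.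

Step 14
Reactants: 18 bis-oxolane
Product: 19 tetralin–oxolane (2'-benzyloxy-5'-[(1S,2S,3S)-7-benzyloxy-3-hydroxy-2,3-bis(hydroxymethyl)-6-methoxy-1,2,3,4-tetrahydronaphthalen-1-yl]-5-[(2R,3R,4S)-4-(4-benzyloxy-3-methoxybenzyl)-4-hydroxy-3-(hydroxymethyl)oxolan-2-yl]-3,3'-dimethoxybiphenyl-2-yl 4-methylbenzenesulfonate)
Conditions: CF3CO2H/CH2Cl2 (1:9), 0 °C to rt; then NaHCO3, MeOH/H2O (cleaves any trifluoroacetate esters)
Reagents that add atoms: none
Why: The acid protonates O1 of the oxolane on the benzyloxy-bearing ring and the para-benzyloxy group expels it as the C5 hydroxymethyl group, giving a benzylic cation; the oxolane on the tosyloxy ring cannot follow, because a para-sulfonyloxy group gives no such stabilisation. The 4-benzyloxy-3-methoxyphenyl ring attached through the CH2 on C4 then attacks the cation with its carbon para to the methoxy group, forming C1–C8a in a Friedel–Crafts alkylation. The closest known reaction is the acid-catalysed isomerisation of 2-aryl-oxolane lignans into aryltetralins (olivil into cycloolivil, lariciresinol into isolariciresinol). The six-membered carbocycle closes in a 6-exo-trig sense onto the exocyclic cationic carbon through a chair-like transition state. The only new stereocentre, C1, is controlled by C2: the biaryl group takes the pseudo-equatorial position anti to the C2 hydroxymethyl group, which should give the 1,2-trans (1S) product, while C2 and C3 are the untouched oxolane C3 and C4. Reclosure of the cation by the freed hydroxyl only regenerates the oxolane of the reacting arm and so drains into the irreversible C–C closure. The step needs arm selectivity and retention of the cis C2 centre of the other arm, both secured by the tosylate, and site selectivity on the nucleophilic ring, secured by the methoxy group para to the reacting carbon and by the six-membered ring size.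

Step 15
Reactants: 19 tetralin–oxolane
Product: 20 tri-O-benzyl target (the 2-hydroxybiphenyl corresponding to 19; benzyl ethers on the other biaryl oxygen, on the tetralin C7 oxygen and on the benzyl-ring phenol of the oxolane half)
Conditions: Mg turnings, MeOH, rt
Reagents that add atoms: none
Why: Reductive desulfonylation of an aryl tosylate: electron transfer to the arenesulfonyl group cleaves the S–O bond at room temperature, without a base strong enough to open the para-hydroxybenzylic ether and without touching benzyl ethers or alcohols.

Step 16
Reactants: 20 tri-O-benzyl target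
Product: 21 target CNP0344108.1
Conditions: H2 (1 atm), Pd/C (10 %), EtOAc/MeOH, rt; stopped after three equivalents
Reagents that add atoms: none
Why: Hydrogenolysis of the three aryl benzyl ethers; phenolic benzyl ethers should cleave much faster in a neutral solvent than the benzylic C–O bond of the oxolane, and no stereocentre is involved.

## Compound list

1 | vanillin | COc1cc(C=O)ccc1O | starting material
2 | dehydrodivanillin | COc1cc(C=O)cc(-c2cc(C=O)cc(OC)c2O)c1O | intermediate
3 | mono-O-benzyl dehydrodivanillin | COc1cc(C=O)cc(-c2cc(C=O)cc(OC)c2O)c1OCc1ccccc1 | intermediate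
4 | O-benzyl-O'-tosyl dehydrodivanillin | COc1cc(C=O)cc(-c2cc(C=O)cc(OC)c2OS(=O)(=O)c2ccc(C)cc2)c1OCc1ccccc1 | intermediate
5 | [4-(benzyloxy)-3-methoxyphenyl]methanol | COc1cc(CO)ccc1OCc1ccccc1 | starting material
6 | 4-(benzyloxy)-3-methoxybenzyl bromide | COc1cc(CBr)ccc1OCc1ccccc1 | intermediate
7 | (S)-malic acid | OC(=O)C[C@H](O)C(=O)O | starting material
8 | 2-[(2S,4S)-2-tert-butyl-5-oxo-1,3-dioxolan-4-yl]acetic acid | CC(C)(C)[C@H]1O[C@@H](CC(=O)O)C(=O)O1 | intermediate
9 | 2-[(2S,4S)-4-(4-benzyloxy-3-methoxybenzyl)-2-tert-butyl-5-oxo-1,3-dioxolan-4-yl]acetic acid | CC(C)(C)[C@H]1O[C@@](Cc2ccc(OCc3ccccc3)c(OC)c2)(CC(=O)O)C(=O)O1 | intermediate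
10 | dimethyl (2S)-2-(4-benzyloxy-3-methoxybenzyl)-2-hydroxybutanedioate | COC(=O)C[C@@](O)(Cc1ccc(OCc2ccccc2)c(OC)c1)C(=O)OC | intermediate
11 | methyl (3S)-3-(4-benzyloxy-3-methoxybenzyl)-3,4-dihydroxybutanoate (diol ester; formed in the flask and not isolated) | COC(=O)C[C@@](O)(Cc1ccc(OCc2ccccc2)c(OC)c1)CO | intermediate
12 | (4S)-4-(4-benzyloxy-3-methoxybenzyl)-4-hydroxyoxolan-2-one | O=C1C[C@@](O)(Cc2ccc(OCc3ccccc3)c(OC)c2)CO1 | intermediate
13 | (4S)-4-(4-benzyloxy-3-methoxybenzyl)-4-(trimethylsilyloxy)oxolan-2-one | O=C1C[C@@](O[Si](C)(C)C)(Cc2ccc(OCc3ccccc3)c(OC)c2)CO1 | intermediate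
14 | bis-aldol adduct, (3R,4S) in both lactones, carbinols mixed | COc1cc(C(O)[C@H]2C(=O)OC[C@]2(O[Si](C)(C)C)Cc2ccc(OCc3ccccc3)c(OC)c2)cc(-c2cc(C(O)[C@H]3C(=O)OC[C@]3(O[Si](C)(C)C)Cc3ccc(OCc4ccccc4)c(OC)c3)cc(OC)c2OS(=O)(=O)c2ccc(C)cc2)c1OCc1ccccc1 | intermediate
15 | bis-silyl hexaol (lactones of 14 reduced, silyl ethers still in place; formed in the flask and not isolated) | COc1cc(C(O)[C@@H](CO)[C@](O[Si](C)(C)C)(CO)Cc2ccc(OCc3ccccc3)c(OC)c2)cc(-c2cc(C(O)[C@@H](CO)[C@](O[Si](C)(C)C)(CO)Cc3ccc(OCc4ccccc4)c(OC)c3)cc(OC)c2OS(=O)(=O)c2ccc(C)cc2)c1OCc1ccccc1 | intermediate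
16 | octaol, two [(2R,3S)-3-(arylmethyl)-1,3,4-trihydroxy-2-(hydroxymethyl)butyl] arms, C1 carbinols mixed | COc1cc(C(O)[C@@H](CO)[C@](O)(CO)Cc2ccc(OCc3ccccc3)c(OC)c2)cc(-c2cc(C(O)[C@@H](CO)[C@](O)(CO)Cc3ccc(OCc4ccccc4)c(OC)c3)cc(OC)c2OS(=O)(=O)c2ccc(C)cc2)c1OCc1ccccc1 | intermediate
17 | bis-lactol, (3S,4S) hemiketals, anomers | COc1cc(C2(O)OC[C@](O)(Cc3ccc(OCc4ccccc4)c(OC)c3)[C@@H]2CO)cc(-c2cc(C3(O)OC[C@](O)(Cc4ccc(OCc5ccccc5)c(OC)c4)[C@@H]3CO)cc(OC)c2OS(=O)(=O)c2ccc(C)cc2)c1OCc1ccccc1 | intermediate
18 | bis-oxolane, (2R,3R,4S) in both rings, tri-O-benzyl mono-O-tosyl | COc1cc([C@@H]2OC[C@](O)(Cc3ccc(OCc4ccccc4)c(OC)c3)[C@@H]2CO)cc(-c2cc([C@@H]3OC[C@](O)(Cc4ccc(OCc5ccccc5)c(OC)c4)[C@@H]3CO)cc(OC)c2OS(=O)(=O)c2ccc(C)cc2)c1OCc1ccccc1 | intermediate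
19 | tetralin–oxolane, tri-O-benzyl mono-O-tosyl target | COc1cc([C@H]2c3cc(OCc4ccccc4)c(OC)cc3C[C@@](O)(CO)[C@@H]2CO)cc(-c2cc([C@@H]3OC[C@](O)(Cc4ccc(OCc5ccccc5)c(OC)c4)[C@@H]3CO)cc(OC)c2OS(=O)(=O)c2ccc(C)cc2)c1OCc1ccccc1 | intermediate
20 | tri-O-benzyl target | COc1cc([C@H]2c3cc(OCc4ccccc4)c(OC)cc3C[C@@](O)(CO)[C@@H]2CO)cc(-c2cc([C@@H]3OC[C@](O)(Cc4ccc(OCc5ccccc5)c(OC)c4)[C@@H]3CO)cc(OC)c2O)c1OCc1ccccc1 | intermediate
21 | CNP0344108.1 | COc1cc(C[C@@]2(O)CO[C@@H](c3cc(OC)c(O)c(-c4cc([C@H]5c6cc(O)c(OC)cc6C[C@@](O)(CO)[C@@H]5CO)cc(OC)c4O)c3)[C@H]2CO)ccc1O | target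

## Step count and least certain steps

Total step count: 16. Longest linear sequence: 12 steps (steps 5 to 16, from (S)-malic acid 7). The biaryl branch (steps 1 to 3) joins at step 10 and the bromide (step 4) at step 6.

**Step 14 (key step).** The most likely failure is on the reacting arm: ionisation that is too slow at acid strengths the benzyl ethers tolerate, partial attack ortho to the methoxy group, or acid-induced loss of benzyl groups, since the arm here is an aryl benzyl ether and not a free phenol. Fallback: setting out from 18, the three benzyl ethers are removed first (H2, Pd/C, EtOAc/MeOH) to give the tris-phenol bis-oxolane monotosylate F1. Its free-phenol arm ionises under far milder acid (HCO2H, or 1 % CF3CO2H in MeCN/H2O), as the natural oxolane lignans do, while the tosylated arm stays inert, and should give the tris-phenol tetralin–oxolane monotosylate F2. Mg in MeOH then removes the tosyl group and the route is rejoined at 21.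

**Step 10.** The enolate of 13 may be attacked on the wrong face (syn to the arylmethyl group) if the silyloxy group proves the larger neighbour in the transition state, which would put the wrong configuration at C3 of both arms. Silyl transfer from the tertiary oxygen to the new aldolate oxygen is a second possible loss if the mixture warms before the quench. Fallback: setting out from 13 and 4, the aldol is run as before. If it delivers the (3S,4S) bis-aldol adduct F3, the stereo-determining event is moved from C–C to C–H bond formation. F3 is deprotonated at both carbinol oxygens and both lactone α-carbons with LiN(i-Pr)2 (excess, THF, −78 °C) and the enolates are protonated kinetically with AcOH at −78 °C. The proton then takes the face the aldehyde had taken, and the carbinol carbon ends on the required side, which brings the route back at 14.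

**Step 12.** Oxidation of the carbinol on the tosyloxy ring may be slow on a polyol adsorbed on MnO2, and any open hydroxy ketone can lose formaldehyde by retro-aldol cleavage or epimerise at C3 before it closes to the hemiketal. Fallback: from 16 the four primary hydroxyls are silylated (t-BuMe2SiCl, imidazole, DMF, 0 °C) to the tetrakis-silyl ether F4. The two benzylic alcohols are oxidised with Dess–Martin periodinane (NaHCO3, CH2Cl2) to the bis(aryl ketone) F5. HF·pyridine in THF then removes the silyl groups, after which the ketones close to the hemiketals and the route is rejoined at 17.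

**Step 2.** Mono-benzylation of a sparingly soluble diol may run on to the dibenzyl ether and leave diol, so that material is lost in recycling. Fallback: the unsymmetrical biaryl is made by cross-coupling instead of by desymmetrisation. From 1, bromination (Br2, AcOH) gives 5-bromovanillin F6. One portion is benzylated (BnBr, K2CO3, DMF) to 4-benzyloxy-3-bromo-5-methoxybenzaldehyde F7, and another is tosylated (TsCl, Et3N) to 2-bromo-4-formyl-6-methoxyphenyl tosylate F8. F7 is borylated (bis(pinacolato)diboron, PdCl2(dppf), KOAc, dioxane, 80 °C) to the pinacol boronate F9. Suzuki–Miyaura coupling of F9 with F8 (Pd(PPh3)4, K2CO3, dioxane/H2O) gives 4, under conditions in which an aryl tosylate does not undergo oxidative addition.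

## Further compounds

F1 | step 14 | tris-phenol bis-oxolane monotosylate (18 without its three benzyl groups) | COc1cc([C@@H]2OC[C@](O)(Cc3ccc(O)c(OC)c3)[C@@H]2CO)cc(-c2cc([C@@H]3OC[C@](O)(Cc4ccc(O)c(OC)c4)[C@@H]3CO)cc(OC)c2OS(=O)(=O)c2ccc(C)cc2)c1O
F2 | step 14 | tris-phenol tetralin–oxolane monotosylate (O-tosyl target) | COc1cc([C@H]2c3cc(O)c(OC)cc3C[C@@](O)(CO)[C@@H]2CO)cc(-c2cc([C@@H]3OC[C@](O)(Cc4ccc(O)c(OC)c4)[C@@H]3CO)cc(OC)c2OS(=O)(=O)c2ccc(C)cc2)c1O
F3 | step 10 | (3S,4S) bis-aldol adduct, C3 epimer of 14 in both lactones | COc1cc(C(O)[C@@H]2C(=O)OC[C@]2(O[Si](C)(C)C)Cc2ccc(OCc3ccccc3)c(OC)c2)cc(-c2cc(C(O)[C@@H]3C(=O)OC[C@]3(O[Si](C)(C)C)Cc3ccc(OCc4ccccc4)c(OC)c3)cc(OC)c2OS(=O)(=O)c2ccc(C)cc2)c1OCc1ccccc1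
F4 | step 12 | tetrakis(tert-butyldimethylsilyl) ether of 16 at the four primary hydroxyls | COc1cc(C(O)[C@@H](CO[Si](C)(C)C(C)(C)C)[C@](O)(CO[Si](C)(C)C(C)(C)C)Cc2ccc(OCc3ccccc3)c(OC)c2)cc(-c2cc(C(O)[C@@H](CO[Si](C)(C)C(C)(C)C)[C@](O)(CO[Si](C)(C)C(C)(C)C)Cc3ccc(OCc4ccccc4)c(OC)c3)cc(OC)c2OS(=O)(=O)c2ccc(C)cc2)c1OCc1ccccc1
F5 | step 12 | bis(aryl ketone) from F4 | COc1cc(C(=O)[C@@H](CO[Si](C)(C)C(C)(C)C)[C@](O)(CO[Si](C)(C)C(C)(C)C)Cc2ccc(OCc3ccccc3)c(OC)c2)cc(-c2cc(C(=O)[C@@H](CO[Si](C)(C)C(C)(C)C)[C@](O)(CO[Si](C)(C)C(C)(C)C)Cc3ccc(OCc4ccccc4)c(OC)c3)cc(OC)c2OS(=O)(=O)c2ccc(C)cc2)c1OCc1ccccc1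
F6 | step 2 | 5-bromovanillin | COc1cc(C=O)cc(Br)c1O
F7 | step 2 | 4-benzyloxy-3-bromo-5-methoxybenzaldehyde | COc1cc(C=O)cc(Br)c1OCc1ccccc1
F8 | step 2 | 2-bromo-4-formyl-6-methoxyphenyl 4-methylbenzenesulfonate | COc1cc(C=O)cc(Br)c1OS(=O)(=O)c1ccc(C)cc1
F9 | step 2 | 4-benzyloxy-3-methoxy-5-(4,4,5,5-tetramethyl-1,3,2-dioxaborolan-2-yl)benzaldehyde | COc1cc(C=O)cc(B2OC(C)(C)C(C)(C)O2)c1OCc1ccccc1
A1 | alternative 1 | 1-aryl-tetralin-2-carbaldehyde with spiro acetonide at C3 | COc1cc(Br)cc(-c2cc([C@H]3c4cc(OCc5ccccc5)c(OC)cc4C[C@]6(OC(C)(C)OC6)[C@@H]3C=O)cc(OC)c2OCc2ccccc2)c1OCc1ccccc1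
A2 | alternative 1 | diarylmethanol with tethered aldehyde (carbinol as either epimer) | COc1cc(Br)cc(-c2cc(C(O)c3cc(OCc4ccccc4)c(OC)cc3C[C@]3(CC=O)COC(C)(C)O3)cc(OC)c2OCc2ccccc2)c1OCc1ccccc1
A3 | alternative 2 | tetralin 3-hydroxy-3-carboxylic acid | COc1cc(Br)cc(-c2cc([C@H]3c4cc(OCc5ccccc5)c(OC)cc4C[C@@](O)(C(=O)O)[C@@H]3COCc6ccccc6)cc(OC)c2OCc2ccccc2)c1OCc1ccccc1
A4 | alternative 2 | 9-aryl-8-(benzyloxymethyl)-8,9-dihydro-5H-benzo[7]annulene-6,7-dione | COc1cc(Br)cc(-c2cc([C@H]3c4cc(OCc5ccccc5)c(OC)cc4CC(=O)C(=O)[C@@H]3COCc3ccccc3)cc(OC)c2OCc2ccccc2)c1OCc1ccccc1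
A5 | alternative 3 | tetralin with C3 carbinol and C2 methyl ester | COc1cc(Br)cc(-c2cc([C@H]3c4cc(OCc5ccccc5)c(OC)cc4C[C@@](O)(CO)[C@@H]3C(=O)OC)cc(OC)c2OCc2ccccc2)c1OCc1ccccc1
A6 | alternative 3 | methyl 3,3-diaryl-2-(3-hydroxyoxetan-3-yl)propanoate | COc1cc(Br)cc(-c2cc([C@@H](c3ccc(OC)c(OCc4ccccc4)c3)[C@@H](C(=O)OC)C3(O)COC3)cc(OC)c2OCc2ccccc2)c1OCc1ccccc1
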